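The route rests on cutting the C5–C5 biaryl bond between ring A (the capsaicin ring, E-alkenyl arm) and ring B (the saturated-arm ring). Ring B is prepared with iodine at C4, where its hydroxyl will later stand, and is raised to the trivalent diacetoxyiodane; unmodified capsaicin is the partner. The key step exploits that on both guaiacol rings C3 carries the methoxy group, so C5 is the only open carbon ortho to the C4 heteroatom: the ring A phenol binds to iodine and a [3,3] shift through the I–O link makes the C5–C5 bond cross-selectively in one operation. Afterwards the C4 iodine of ring B is exchanged for hydroxyl.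

Key step: step 5

Assumption: vanillyl numbering is used on both rings (C1 carries the CH2N arm, C3 the methoxy group, C4 the oxygen or iodine, C5 the coupling carbon); ring A is the capsaicin-derived ring and ring B the dihydro ring.

Step 1
Reactants: 1 methyl 4-iodo-3-methoxybenzoate
Product: 2 (4-iodo-3-methoxyphenyl)methanol
Conditions: iBu2AlH (2.5 equiv), CH2Cl2, −78 to 0 °C; aq. potassium sodium tartrate (KNaC4H4O6) work-up
Reagents that add atoms: none
Why: Hydride reduction of an aryl ester with iBu2AlH at low temperature should stop cleanly at the benzylic alcohol and leave the aryl C–I bond untouched.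

Step 2
Reactants: 2 (4-iodo-3-methoxyphenyl)methanol
Product: 4 (4-iodo-3-methoxyphenyl)methanamine, via benzylic azide 3 (not isolated)
Conditions: (PhO)2P(O)N3 (1.2 equiv), DBU (1.3 equiv), toluene, 0 °C to rt; then PPh3 (1.5 equiv), THF/H2O, 50 °C; acid–base extraction
Reagents that add atoms: diphenylphosphoryl azide, [N-]=[N+]=NP(=O)(Oc1ccccc1)Oc1ccccc1
Why: Azidation of the primary benzylic alcohol with diphenylphosphoryl azide and DBU, followed in the same flask by Staudinger reduction, should give the amine without isolating the azide and without a hydride or hydrogenation step that could cleave the C–I bond.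

Step 3
Reactants: 4 (4-iodo-3-methoxyphenyl)methanamine; 5 8-methylnonanoic acid
Product: 6 N-[(4-iodo-3-methoxyphenyl)methyl]-8-methylnonanamide
Conditions: EDC (free base, 1.2 equiv), HOBt (1.0 equiv), CH2Cl2, 0 °C to rt
Reagents that add atoms: none
Why: Carbodiimide-mediated amide coupling of an unhindered primary benzylic amine with a simple aliphatic acid is a routine, high-confidence bond formation.

Step 4
Reactants: 6 N-[(4-iodo-3-methoxyphenyl)methyl]-8-methylnonanamide
Product: 7 N-{[4-(diacetoxyiodo)-3-methoxyphenyl]methyl}-8-methylnonanamide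
Conditions: NaBO3·4H2O (10 equiv), AcOH, 45 °C; aqueous work-up, trituration with hexane/Et2O
Reagents that add atoms: acetic acid, CC(=O)O
Why: Perborate in acetic acid generates peracetic acid, which should oxidise the electron-rich aryl iodide to the aryl diacetoxyiodane, while the saturated amide arm offers nothing a peracid attacks.

Step 5
Reactants: 7 N-{[4-(diacetoxyiodo)-3-methoxyphenyl]methyl}-8-methylnonanamide; 8 capsaicin, (6E)-N-[(4-hydroxy-3-methoxyphenyl)methyl]-8-methylnon-6-enamide
Product: 10 (6E)-N-({2-hydroxy-2'-iodo-3,3'-dimethoxy-5'-[(8-methylnonanamido)methyl]biphenyl-5-yl}methyl)-8-methylnon-6-enamide, via acetoxy(aryloxy)iodane 9 (not isolated)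
Conditions: 8 (1.3 equiv), CH2Cl2/(CF3)2CHOH 9:1, −40 °C; slow addition of 7 in CH2Cl2; then to 0 °C
Reagents that add atoms: none
Why: The capsaicin hydroxyl replaces one acetate on the trivalent iodine of 7 to give 9, whose six-atom chain C5(ring A)–C4(ring A)–O–I–C4(ring B)–C5(ring B) undergoes a concerted [3,3] shift that makes the C5–C5 bond as the I–O bond breaks and iodine falls to the monovalent state; loss of the second acetate as acetic acid and two proton shifts then restore both arenes. The closest known reaction type is the iodonio-Claisen dehydrogenative coupling of aryl(diacyloxy)iodanes with phenols to 2-hydroxy-2'-iodobiaryls. No ring is closed and no stereocentre is formed; the E alkene is a spectator because neither free peracid nor electrophilic halogen is present. Cross-selectivity is required and is secured because only ring B carries the oxidising iodine and only ring A carries a free hydroxyl, so neither homodimer can arise by this path. Site selectivity is secured because C3 of each ring bears methoxy, leaving C5 as the only hydrogen-bearing carbon ortho to the I–O link on either side. Chemoselectivity over oxidative dearomatisation of the guaiacol is sought through the cold, non-nucleophilic medium and by keeping the phenol in excess over the iodane throughout the addition.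

Step 6
Reactants: 10 (6E)-N-({2-hydroxy-2'-iodo-3,3'-dimethoxy-5'-[(8-methylnonanamido)methyl]biphenyl-5-yl}methyl)-8-methylnon-6-enamide
Product: 11 (6E)-N-({2-[(tert-butyldimethylsilyl)oxy]-2'-iodo-3,3'-dimethoxy-5'-[(8-methylnonanamido)methyl]biphenyl-5-yl}methyl)-8-methylnon-6-enamide
Conditions: TBSCl (1.5 equiv), imidazole (3 equiv), DMF, rt to 40 °C
Reagents that add atoms: tert-butyldimethylsilyl chloride, CC(C)(C)[Si](C)(C)Cl
Why: Imidazole-promoted O-silylation of the phenol should cap the ring A oxygen so that it can neither attack the metalated C4 of ring B (dibenzofuran closure) nor bind boron in the next step.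

Step 7
Reactants: 11 (6E)-N-({2-[(tert-butyldimethylsilyl)oxy]-2'-iodo-3,3'-dimethoxy-5'-[(8-methylnonanamido)methyl]biphenyl-5-yl}methyl)-8-methylnon-6-enamide
Product: 13 (6E)-N-({2-[(tert-butyldimethylsilyl)oxy]-2'-hydroxy-3,3'-dimethoxy-5'-[(8-methylnonanamido)methyl]biphenyl-5-yl}methyl)-8-methylnon-6-enamide, via pinacol boronate 12 (not isolated)
Conditions: B2pin2 (1.5 equiv), Pd2(dba)3 (2.5 mol%), XPhos (10 mol%), KOAc (3 equiv), 1,4-dioxane, 90 °C; then NaBO3·4H2O (5 equiv), THF/H2O, rt
Reagents that add atoms: sodium perborate tetrahydrate, [Na+].[O-]OB=O.O.O.O.O (the new phenolic oxygen); bis(pinacolato)diboron, CC1(C)OB(OC1(C)C)B1OC(C)(C)C(C)(C)O1 (the boryl group of 12 only)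
Why: Miyaura borylation with a bulky biaryl phosphine suited to doubly ortho-flanked aryl halides, followed by perborate oxidation of the C–B bond through a 1,2-aryl shift from boron to oxygen, should replace iodine by hydroxyl at the same carbon without affecting the alkene, amides or silyl ether.

Step 8
Reactants: 13 (6E)-N-({2-[(tert-butyldimethylsilyl)oxy]-2'-hydroxy-3,3'-dimethoxy-5'-[(8-methylnonanamido)methyl]biphenyl-5-yl}methyl)-8-methylnon-6-enamide
Product: 14 6'',7''-dihydro-5',5'''-dicapsaicin, (6E)-N-({2,2'-dihydroxy-3,3'-dimethoxy-5'-[(8-methylnonanamido)methyl]biphenyl-5-yl}methyl)-8-methylnon-6-enamide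
Conditions: Bu4NF (1.2 equiv), AcOH (1.2 equiv), THF, 0 °C to rt
Reagents that add atoms: none
Why: Fluoride cleavage of the aryl silyl ether, buffered with acetic acid so that the electron-rich biphenol is not left as an air-sensitive phenoxide, should release the target with the E alkene unchanged.

Compound list
1 | methyl 4-iodo-3-methoxybenzoate | COC(=O)c1ccc(I)c(OC)c1 | starting material
2 | (4-iodo-3-methoxyphenyl)methanol | OCc1ccc(I)c(OC)c1 | intermediate
3 | 4-(azidomethyl)-1-iodo-2-methoxybenzene | [N-]=[N+]=NCc1ccc(I)c(OC)c1 | intermediate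
4 | (4-iodo-3-methoxyphenyl)methanamine | NCc1ccc(I)c(OC)c1 | intermediate
5 | 8-methylnonanoic acid | CC(C)CCCCCCC(=O)O | starting material
6 | N-[(4-iodo-3-methoxyphenyl)methyl]-8-methylnonanamide | COc1cc(CNC(=O)CCCCCCC(C)C)ccc1I | intermediate
7 | N-{[4-(diacetoxyiodo)-3-methoxyphenyl]methyl}-8-methylnonanamide | CC(=O)OI(OC(C)=O)c1ccc(CNC(=O)CCCCCCC(C)C)cc1OC | intermediate
8 | capsaicin, (6E)-N-[(4-hydroxy-3-methoxyphenyl)methyl]-8-methylnon-6-enamide | COc1cc(CNC(=O)CCCC/C=C/C(C)C)ccc1O | starting material
9 | acetoxy(aryl)(aryloxy)iodane: iodine bound to C4 of ring B, to one acetate and to the C4 oxygen of capsaicin | COc1cc(CNC(=O)CCCC/C=C/C(C)C)ccc1OI(OC(C)=O)c1ccc(CNC(=O)CCCCCCC(C)C)cc1OC | intermediate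
10 | (6E)-N-({2-hydroxy-2'-iodo-3,3'-dimethoxy-5'-[(8-methylnonanamido)methyl]biphenyl-5-yl}methyl)-8-methylnon-6-enamide | COc1cc(CNC(=O)CCCC/C=C/C(C)C)cc(-c2cc(CNC(=O)CCCCCCC(C)C)cc(OC)c2I)c1O | intermediate
11 | tert-butyldimethylsilyl ether of 10 at the ring A phenol | COc1cc(CNC(=O)CCCC/C=C/C(C)C)cc(-c2cc(CNC(=O)CCCCCCC(C)C)cc(OC)c2I)c1O[Si](C)(C)C(C)(C)C | intermediate
12 | pinacol boronate of 11 (boron at C4 of ring B in place of iodine) | COc1cc(CNC(=O)CCCC/C=C/C(C)C)cc(-c2cc(CNC(=O)CCCCCCC(C)C)cc(OC)c2B3OC(C)(C)C(C)(C)O3)c1O[Si](C)(C)C(C)(C)C | intermediate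
13 | mono-silyl ether of the target (ring A O-TBS, ring B free phenol) | COc1cc(CNC(=O)CCCC/C=C/C(C)C)cc(-c2cc(CNC(=O)CCCCCCC(C)C)cc(OC)c2O)c1O[Si](C)(C)C(C)(C)C | intermediate
14 | 6'',7''-dihydro-5',5'''-dicapsaicin | COc1cc(CNC(=O)CCCC/C=C/C(C)C)cc(-c2cc(CNC(=O)CCCCCCC(C)C)cc(OC)c2O)c1O | target

Total step count: 8. Longest linear sequence: 8 steps (1 to 14); capsaicin 8 and acid 5 enter convergently.

Steps most likely to fail

Step 5. After ligand exchange, ionisation of the I–O bond and capture of the guaiacol ring by acetate (oxidative dearomatisation), or oxidation at the para-benzylic position, may outrun the sigmatropic shift. The fallback makes the C5–C5 bond by Suzuki–Miyaura coupling of two pre-functionalised halves, both drawn from 8. Hydrogenation of 8 (H2, Pd/C, EtOH) should give dihydrocapsaicin F1. Bromination ortho to the phenol (NBS, MeCN, 0 °C) should give 5-bromodihydrocapsaicin F2. Miyaura borylation (excess B2pin2, PdCl2(dppf), KOAc, dioxane, 90 °C) should give the pinacol boronate F3. Separately, iodination of 8 at C5 (I2, NaHCO3, THF/H2O, 0 °C) should give 5-iodocapsaicin F4, since phenoxide iodination is much faster than the reversible addition of iodine to the disubstituted alkene. Coupling of F3 with F4 (PdCl2(dppf), K2CO3, dioxane/H2O, 80 °C) would come back to the route at target 14, so steps 6 to 8 are not needed.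

Step 7. Oxidative addition and transmetalation at the C–I bond flanked by methoxy and aryl may be slow enough for hydrodeiodination to compete. Partial loss of the silyl group could also open the way to C–O ring closure. The fallback introduces boron without palladium, setting out from 11. Treatment with iPrMgCl·LiCl (3.3 equiv, of which two deprotonate the amide N–H groups) in THF at −20 °C should effect iodine–magnesium exchange, assisted by the ortho methoxy group. Quenching with B(OMe)3 and aqueous work-up should give the arylboronic acid F5, which is oxidised in the same flask with NaBO3·4H2O and rejoins the route at 13.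

Step 4. Oxidation may stall, or the diacetate may hydrolyse to ill-defined iodosyl oligomers during isolation, leaving an oxidant of uncertain ligand set and titre. The fallback sets out from 6 and uses a different oxidant and ligand set. Oxidation with KHSO5 (as 2KHSO5·KHSO4·K2SO4) in CF3CO2H/CHCl3 at rt should give the bis(trifluoroacetoxy)iodane F6. After filtration and evaporation, F6 is used crude in place of 7 in the coupling with 8 (CH2Cl2, −60 °C, no fluoroalcohol, since trifluoroacetate is the better leaving ligand) and comes back to the route at 10.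

Further compounds
F1 | step 5 | dihydrocapsaicin, N-[(4-hydroxy-3-methoxyphenyl)methyl]-8-methylnonanamide | COc1cc(CNC(=O)CCCCCCC(C)C)ccc1O
F2 | step 5 | 5-bromodihydrocapsaicin, N-[(3-bromo-4-hydroxy-5-methoxyphenyl)methyl]-8-methylnonanamide | COc1cc(CNC(=O)CCCCCCC(C)C)cc(Br)c1O
F3 | step 5 | N-{[4-hydroxy-3-methoxy-5-(4,4,5,5-tetramethyl-1,3,2-dioxaborolan-2-yl)phenyl]methyl}-8-methylnonanamide | COc1cc(CNC(=O)CCCCCCC(C)C)cc(B2OC(C)(C)C(C)(C)O2)c1O
F4 | step 5 | 5-iodocapsaicin, (6E)-N-[(4-hydroxy-3-iodo-5-methoxyphenyl)methyl]-8-methylnon-6-enamide | COc1cc(CNC(=O)CCCC/C=C/C(C)C)cc(I)c1O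
F5 | step 7 | arylboronic acid corresponding to 11 (B(OH)2 at C4 of ring B in place of iodine) | COc1cc(CNC(=O)CCCC/C=C/C(C)C)cc(-c2cc(CNC(=O)CCCCCCC(C)C)cc(OC)c2B(O)O)c1O[Si](C)(C)C(C)(C)C
F6 | step 4 | N-({4-[bis(trifluoroacetoxy)iodo]-3-methoxyphenyl}methyl)-8-methylnonanamide | COc1cc(CNC(=O)CCCCCCC(C)C)ccc1I(OC(=O)C(F)(F)F)OC(=O)C(F)(F)F
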